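**Retrosynthetic overview**
1. Feature: in the 4-hydroxy-3-methyl-5-ylidenefuran-2(5H)-one ring, O1, C5 (with its exocyclic =CH) and C4 are the enol form of a 2-oxo carboxylic acid. C2, C3 and the C3 methyl group are a propionate, so the ring is cut at C3–C4 and O1–C2 together.
2. This cut gives the enolate of methyl propionate and a (Z)-3-alkylidene-1,4-dioxaspiro[4.5]decan-2-one. In it, cyclohexanone masks the enol oxygen and the acid and also activates the carbonyl group.
3. The ylidene C=C is cut by a Wittig reaction into the full chain aldehyde and a phosphonium salt made from glycolic acid and cyclohexanone.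
4. The chain is cut at the C8–C9 single bond of the diene, giving an E-iodoalkene and the alkenyl metal from carboalumination of 3-(pent-4-ynyl)furan. Its (2S,6S)-2,6-dimethylheptane-1,7-diyl core is C2-symmetric and comes from a twofold auxiliary-controlled methylation of a pimelic bis-imide.
5. Ring order: the furan is bought, the dioxolanone ring is made first as a temporary carrier, and the tetronic acid ring closes last while the dioxolanone ring is consumed.

Key step: step 16

Assumption: the tetronic acid is taken as the 4-hydroxy (enol) tautomer drawn in the target, and the brominated carbon of the dioxolanone reagents is racemic, which has no consequence because it becomes sp2 in the phosphorane.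

**Step 1**
Reactants: 1 glycolic acid; 2 cyclohexanone
Product: 3 1,4-dioxaspiro[4.5]decan-2-one
Conditions: p-TsOH·H2O (cat.), toluene, Dean–Stark, reflux
Reagents that add atoms: none
Why: Acid-catalysed condensation of an α-hydroxy acid with a ketone under azeotropic water removal (dioxolanone formation) binds the hydroxyl and the carboxyl group of 1 into one five-membered acylal ring.

**Step 2**
Reactants: 3 1,4-dioxaspiro[4.5]decan-2-one
Product: 4 3-bromo-1,4-dioxaspiro[4.5]decan-2-one (racemic)
Conditions: NBS, AIBN (cat.), PhCF3, reflux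
Reagents that add atoms: N-bromosuccinimide O=C1CCC(=O)N1Br
Why: Wohl–Ziegler radical bromination picks the C3–H bond because the derived radical is captodatively stabilised by the ring oxygen and the carbonyl group, and the racemic centre it creates becomes sp2 in step 15.

**Step 3**
Reactants: 4 3-bromo-1,4-dioxaspiro[4.5]decan-2-one
Product: 5 (2-oxo-1,4-dioxaspiro[4.5]decan-3-yl)triphenylphosphonium bromide (racemic)
Conditions: PPh3, toluene, rt → 40 °C
Reagents that add atoms: triphenylphosphine c1ccc(cc1)P(c1ccccc1)c1ccccc1
Why: Quaternisation of triphenylphosphine by the highly reactive α-alkoxy α-bromo lactone (phosphonium salt formation) should deliver a salt that precipitates from toluene and needs no chromatography.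

**Step 4**
Reactants: 6 heptanedioyl dichloride (pimeloyl chloride); 7 (S)-4-benzyl-1,3-oxazolidin-2-one (2 equiv)
Product: 8 (4S,4'S)-3,3'-(heptanedioyl)bis(4-benzyl-1,3-oxazolidin-2-one)
Conditions: Et3N, DMAP (cat.), CH2Cl2, 0 °C → rt
Reagents that add atoms: none
Why: DMAP-catalysed N-acylation of the oxazolidinone at both acid chloride ends gives the C2-symmetric bis-imide without touching the auxiliary stereocentres.

**Step 5**
Reactants: 8 (4S,4'S)-3,3'-(heptanedioyl)bis(4-benzyl-1,3-oxazolidin-2-one)
Product: 10 (4S,4'S)-3,3'-[(2S,6S)-2,6-dimethylheptanedioyl]bis(4-benzyl-1,3-oxazolidin-2-one), via bis(sodium enolate) 9 (not isolated)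
Conditions: 8 added to NaHMDS (2.3 equiv), THF, −78 °C; MeI (excess), −78 → −40 °C
Reagents that add atoms: iodomethane CI
Why: Twofold Evans asymmetric alkylation: each chelated Z-enolate is methylated on the face remote from the benzyl group of the (S)-auxiliary, which sets both new centres as S, inverse addition to excess base keeps the lifetime of a mono-enolate short, and stereochemical leakage ends up in diastereomers that can be removed by crystallisation or chromatography.

**Step 6**
Reactants: 10 (4S,4'S)-3,3'-[(2S,6S)-2,6-dimethylheptanedioyl]bis(4-benzyl-1,3-oxazolidin-2-one)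
Product: 11 (2S,6S)-2,6-dimethylheptane-1,7-diol
Conditions: LiBH4, MeOH (additive), THF, 0 °C
Reagents that add atoms: none
Why: Reductive removal of the auxiliaries with lithium borohydride reduces the exocyclic imide carbonyl groups to primary alcohols without epimerisation and returns 7 for reuse.

**Step 7**
Reactants: 11 (2S,6S)-2,6-dimethylheptane-1,7-diol
Product: 13 (2S,6S)-7-[(tert-butyldimethylsilyl)oxy]-2,6-dimethylheptan-1-ol, via monosodium alkoxide 12 (not isolated)
Conditions: NaH (1.0 equiv), THF, rt; TBSCl (1.0 equiv), rt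
Reagents that add atoms: tert-butyldimethylsilyl chloride CC(C)(C)[Si](C)(C)Cl
Why: Monosilylation of a symmetrical diol through its poorly soluble monosodium alkoxide favours the mono-ether, and because 11 is C2-symmetric its two hydroxyl groups are homotopic so that either one leads to the same compound 13.

**Step 8**
Reactants: 13 (2S,6S)-7-[(tert-butyldimethylsilyl)oxy]-2,6-dimethylheptan-1-ol
Product: 14 (2S,6S)-7-[(tert-butyldimethylsilyl)oxy]-2,6-dimethylheptanal
Conditions: TPAP (5 mol %), NMO, 4 Å MS, CH2Cl2, rt
Reagents that add atoms: none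
Why: Ley–Griffith oxidation stops at the aldehyde under neutral anhydrous conditions, so the α-methyl centre and the silyl ether should persist.

**Step 9**
Reactants: 14 (2S,6S)-7-[(tert-butyldimethylsilyl)oxy]-2,6-dimethylheptanal
Product: 15 tert-butyl{[(2S,6S,7E)-8-iodo-2,6-dimethyloct-7-en-1-yl]oxy}dimethylsilane
Conditions: CrCl2, CHI3, dioxane–THF (6:1), 0 °C → rt
Reagents that add atoms: iodoform IC(I)I
Why: Takai olefination with the geminal dichromium species from iodoform gives the E-iodoalkene through the less crowded anti elimination, is helped by the α-branch and the dioxane co-solvent, and is not basic enough to epimerise the aldehyde.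

**Step 10**
Reactants: 16 3-bromofuran; 17 (5-chloropent-1-yn-1-yl)trimethylsilane
Product: 19 [5-(furan-3-yl)pent-1-yn-1-yl]trimethylsilane, via Grignard reagent 18 (not isolated)
Conditions: 17, Mg, THF, reflux; then 16, PdCl2(dppf) (3 mol %), THF, 0 → 45 °C
Reagents that add atoms: none
Why: Kumada–Corriu coupling of a primary alkyl Grignard reagent with a heteroaryl bromide, in which the large bite angle of dppf speeds reductive elimination over β-hydride loss and the silyl cap keeps the alkyne from being deprotonated.

**Step 11**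
Reactants: 19 [5-(furan-3-yl)pent-1-yn-1-yl]trimethylsilane
Product: 20 3-(pent-4-yn-1-yl)furan
Conditions: K2CO3 (cat.), MeOH, rt; pentane extraction, careful concentration (volatile)
Reagents that add atoms: none
Why: Base-catalysed methanolysis of the alkynyl C–Si bond (protodesilylation) frees the terminal alkyne and leaves the furan untouched.

**Step 12**
Reactants: 15 tert-butyl{[(2S,6S,7E)-8-iodo-2,6-dimethyloct-7-en-1-yl]oxy}dimethylsilane; 20 3-(pent-4-yn-1-yl)furan (1.3 equiv)
Product: 23 tert-butyl{[(2S,6S,7E,9E)-13-(furan-3-yl)-2,6,10-trimethyltrideca-7,9-dien-1-yl]oxy}dimethylsilane, via alkenylalane 21 (not isolated), via alkenylzinc chloride 22 (not isolated)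
Conditions: 20, Me3Al, Cp2ZrCl2 (cat.), CH2Cl2, 0 °C → rt; volatiles removed in vacuo; ZnCl2, THF; 15, Pd(PPh3)4 (5 mol %), rt
Reagents that add atoms: trimethylaluminium C[Al](C)C
Why: Zirconium-catalysed syn-carboalumination puts methyl on the internal and aluminium on the terminal alkyne carbon, and the Negishi coupling that follows Al-to-Zn exchange runs with retention at both sp2 partners, so the E,E-diene follows directly from the geometries of 15 and 21.

**Step 13**
Reactants: 23 tert-butyl{[(2S,6S,7E,9E)-13-(furan-3-yl)-2,6,10-trimethyltrideca-7,9-dien-1-yl]oxy}dimethylsilane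
Product: 24 (2S,6S,7E,9E)-13-(furan-3-yl)-2,6,10-trimethyltrideca-7,9-dien-1-ol
Conditions: TBAF, THF, 0 °C → rt
Reagents that add atoms: none
Why: Fluoride-induced cleavage of the Si–O bond, driven by the strong Si–F bond, affects neither the diene, the furan nor the methine centres.

**Step 14**
Reactants: 24 (2S,6S,7E,9E)-13-(furan-3-yl)-2,6,10-trimethyltrideca-7,9-dien-1-ol
Product: 25 (2S,6S,7E,9E)-13-(furan-3-yl)-2,6,10-trimethyltrideca-7,9-dienal
Conditions: TPAP (5 mol %), NMO, 4 Å MS, CH2Cl2, 0 °C → rt
Reagents that add atoms: none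
Why: Ley–Griffith oxidation is mild and neutral enough to spare the furan and the diene and to deliver the α-methyl aldehyde without epimerisation, the aldehyde being used at once.

**Step 15**
Reactants: 5 (2-oxo-1,4-dioxaspiro[4.5]decan-3-yl)triphenylphosphonium bromide; 25 (2S,6S,7E,9E)-13-(furan-3-yl)-2,6,10-trimethyltrideca-7,9-dienal
Product: 27 (3Z)-3-[(2S,6S,7E,9E)-13-(furan-3-yl)-2,6,10-trimethyltrideca-7,9-dien-1-ylidene]-1,4-dioxaspiro[4.5]decan-2-one, via phosphorane 26 (not isolated)
Conditions: 5, DABCO (1 equiv to 5), CH2Cl2, 0 °C; then 25, rt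
Reagents that add atoms: none
Why: Wittig olefination with a carbonyl-stabilised phosphorane places the chain anti to the lactone carbonyl group and hence cis to the ring oxygen (Z), and the weak amine base, consumed in freeing 26 before the aldehyde is added, should leave the α-methyl centre of 25 unchanged.

**Step 16**
Reactants: 27 (3Z)-3-[(2S,6S,7E,9E)-13-(furan-3-yl)-2,6,10-trimethyltrideca-7,9-dien-1-ylidene]-1,4-dioxaspiro[4.5]decan-2-one; 28 methyl propionate
Product: 32 (5Z)-5-[(2S,6S,7E,9E)-13-(furan-3-yl)-2,6,10-trimethyltrideca-7,9-dien-1-ylidene]-4-hydroxy-3-methylfuran-2(5H)-one (target), via lithium enolate 29 (not isolated), via open-chain keto ester enolate 30 (not isolated), via lithium tetronate 31 (not isolated)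
Conditions: 28 (3.3 equiv), LDA (3.0 equiv), THF, −78 °C; add 27, −78 → 0 °C; cold 1 M HCl to pH 2
Reagents that add atoms: none
Why: Enolate 29 adds 1,2 to the acylal carbonyl carbon of 27 (new bond C3–C4 of the target), the tetrahedral alkoxide collapses with cleavage of the ring acyl C–O bond, the hemiketal alkoxide so formed loses cyclohexanone, and the oxygen of the resulting Z-enolate 30 attacks the methyl ester (new bond O1–C2) with loss of methoxide. The closest known reaction type is exactly this crossed Claisen acylation followed by lactonisation, established for ester enolates and 5-ylidene-1,3-dioxolan-4-ones as a route to 5-ylidenetetronic acids and pulvinones. The one ring formed closes in the 5-exo-trig mode, oxygen onto the ester carbonyl carbon. No stereocentre is created, since C3 is only transiently sp3 in 30, and the two chain methines stay untouched as long as no free amide base remains to abstract the allylic methine proton, which is why the ester is used in slight excess over LDA. The step needs carbonyl rather than conjugate attack and retention of the Z geometry: a hard lithium enolate at −78 °C, a carbonyl group activated by a good leaving group, and a β-carbon that is shielded by the branched chain and enriched in electrons by the α-oxygen favour the first, while the dioxolanone ring locks the geometry until O1 is released and Z remains the more stable arrangement afterwards because the chain then points away from the C4 oxygen. Deprotonation of the acidic product to tetronate 31 by a second equivalent of 29 pulls the sequence forward, and the third equivalent covers enolate lost to the liberated ketone.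

**Compound list**
1 | glycolic acid | OCC(=O)O | starting material
2 | cyclohexanone | O=C1CCCCC1 | starting material
3 | 1,4-dioxaspiro[4.5]decan-2-one | O=C1COC2(CCCCC2)O1 | intermediate
4 | 3-bromo-1,4-dioxaspiro[4.5]decan-2-one (racemic) | O=C1OC2(CCCCC2)OC1Br | intermediate
5 | (2-oxo-1,4-dioxaspiro[4.5]decan-3-yl)triphenylphosphonium bromide (racemic) | O=C1OC2(CCCCC2)OC1[P+](c1ccccc1)(c1ccccc1)c1ccccc1.[Br-] | intermediate
6 | heptanedioyl dichloride | O=C(Cl)CCCCCC(=O)Cl | starting material
7 | (S)-4-benzyl-1,3-oxazolidin-2-one | O=C1OC[C@H](Cc2ccccc2)N1 | starting material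
8 | (4S,4'S)-3,3'-(heptanedioyl)bis(4-benzyl-1,3-oxazolidin-2-one) | O=C(CCCCCC(=O)N1[C@@H](Cc2ccccc2)COC1=O)N1[C@@H](Cc2ccccc2)COC1=O | intermediate
9 | bis(sodium Z-enolate) of 8 (not isolated) | [Na+].[Na+].[O-]/C(=C\CCC/C=C(\[O-])N1[C@@H](Cc2ccccc2)COC1=O)N1[C@@H](Cc2ccccc2)COC1=O | intermediate
10 | (4S,4'S)-3,3'-[(2S,6S)-2,6-dimethylheptanedioyl]bis(4-benzyl-1,3-oxazolidin-2-one) | O=C([C@@H](C)CCC[C@H](C)C(=O)N1[C@@H](Cc2ccccc2)COC1=O)N1[C@@H](Cc2ccccc2)COC1=O | intermediate
11 | (2S,6S)-2,6-dimethylheptane-1,7-diol | OC[C@@H](C)CCC[C@H](C)CO | intermediate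
12 | monosodium alkoxide of 11 (not isolated) | [Na+].[O-]C[C@@H](C)CCC[C@H](C)CO | intermediate
13 | (2S,6S)-7-[(tert-butyldimethylsilyl)oxy]-2,6-dimethylheptan-1-ol | CC(C)(C)[Si](C)(C)OC[C@@H](C)CCC[C@H](C)CO | intermediate
14 | (2S,6S)-7-[(tert-butyldimethylsilyl)oxy]-2,6-dimethylheptanal | CC(C)(C)[Si](C)(C)OC[C@@H](C)CCC[C@H](C)C=O | intermediate
15 | tert-butyl{[(2S,6S,7E)-8-iodo-2,6-dimethyloct-7-en-1-yl]oxy}dimethylsilane | CC(C)(C)[Si](C)(C)OC[C@@H](C)CCC[C@H](C)/C=C/I | intermediate
16 | 3-bromofuran | Brc1ccoc1 | starting material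
17 | (5-chloropent-1-yn-1-yl)trimethylsilane | C[Si](C)(C)C#CCCCCl | starting material
18 | [5-(trimethylsilyl)pent-4-yn-1-yl]magnesium chloride (not isolated) | C[Si](C)(C)C#CCCC[Mg]Cl | intermediate
19 | [5-(furan-3-yl)pent-1-yn-1-yl]trimethylsilane | C[Si](C)(C)C#CCCCc1ccoc1 | intermediate
20 | 3-(pent-4-yn-1-yl)furan | C#CCCCc1ccoc1 | intermediate
21 | [(1E)-5-(furan-3-yl)-2-methylpent-1-en-1-yl]dimethylalane (not isolated) | C[Al](C)/C=C(\C)CCCc1ccoc1 | intermediate
22 | [(1E)-5-(furan-3-yl)-2-methylpent-1-en-1-yl]zinc chloride (not isolated) | Cl[Zn]/C=C(\C)CCCc1ccoc1 | intermediate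
23 | tert-butyl{[(2S,6S,7E,9E)-13-(furan-3-yl)-2,6,10-trimethyltrideca-7,9-dien-1-yl]oxy}dimethylsilane | CC(C)(C)[Si](C)(C)OC[C@@H](C)CCC[C@H](C)/C=C/C=C(\C)CCCc1ccoc1 | intermediate
24 | (2S,6S,7E,9E)-13-(furan-3-yl)-2,6,10-trimethyltrideca-7,9-dien-1-ol | OC[C@@H](C)CCC[C@H](C)/C=C/C=C(\C)CCCc1ccoc1 | intermediate
25 | (2S,6S,7E,9E)-13-(furan-3-yl)-2,6,10-trimethyltrideca-7,9-dienal | O=C[C@@H](C)CCC[C@H](C)/C=C/C=C(\C)CCCc1ccoc1 | intermediate
26 | 3-(triphenyl-λ5-phosphanylidene)-1,4-dioxaspiro[4.5]decan-2-one (not isolated) | O=C1OC2(CCCCC2)OC1=P(c1ccccc1)(c1ccccc1)c1ccccc1 | intermediate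
27 | (3Z)-3-[(2S,6S,7E,9E)-13-(furan-3-yl)-2,6,10-trimethyltrideca-7,9-dien-1-ylidene]-1,4-dioxaspiro[4.5]decan-2-one | O=C1OC2(CCCCC2)O/C1=C\[C@@H](C)CCC[C@H](C)/C=C/C=C(\C)CCCc1ccoc1 | intermediate
28 | methyl propionate | CCC(=O)OC | starting material
29 | lithium 1-methoxyprop-1-en-1-olate, methyl cis to OMe (not isolated; geometry without consequence) | C/C=C(\OC)[O-].[Li+] | intermediate
30 | lithium (4Z)-enolate of methyl (6S,10S,11E,13E)-17-(furan-3-yl)-2,6,10,14-tetramethyl-3,4-dioxoheptadeca-11,13-dienoate, C2 unassigned (not isolated) | COC(=O)C(C)C(=O)/C([O-])=C/[C@@H](C)CCC[C@H](C)/C=C/C=C(\C)CCCc1ccoc1.[Li+] | intermediate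
31 | lithium tetronate of 32 (not isolated) | CC1=C([O-])/C(=C/[C@@H](C)CCC[C@H](C)/C=C/C=C(\C)CCCc2ccoc2)OC1=O.[Li+] | intermediate
32 | (5Z)-5-[(2S,6S,7E,9E)-13-(furan-3-yl)-2,6,10-trimethyltrideca-7,9-dien-1-ylidene]-4-hydroxy-3-methylfuran-2(5H)-one | CC1=C(O)/C(=C/[C@@H](C)CCC[C@H](C)/C=C/C=C(\C)CCCc2ccoc2)OC1=O | target

**Step count**
Total: 16 steps.
Longest linear sequence: 11 steps (steps 4–9 and 12–16, from 6 and 7). Steps 1–3 and steps 10–11 are convergent branches.

**Steps most likely to fail**

**1. Step 16.**
- What may go wrong: the enolate may add in conjugate fashion at the ylidene carbon. The allylic methine proton may be removed, with erosion of the configuration next to the ring. The sequence may also stall at the doubly deprotonated open-chain stage, so that lactonisation stays incomplete.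
- Fallback: the ylidene bond is attached to a preformed, O-protected tetronate instead of building the ring. It sets out from aldehyde 25 and comes back at target 32.
- Purchased 4-hydroxy-3-methylfuran-2(5H)-one is O-methylated (Me2SO4, K2CO3, acetone) to 4-methoxy-3-methylfuran-2(5H)-one F1.
- An LDA-mediated aldol addition of F1 through its C5 position to 25 (THF, −78 °C) should give the hydroxyalkyl tetronate F2 as a mixture at the two new centres.
- Mesylation (MsCl, Et3N, CH2Cl2, 0 °C) gives the mesylate F3.
- DBU-induced E1cB elimination removes both new centres and should give the more stable Z-ylidene methyl tetronate F4.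
- SN2 demethylation with lithium propane-1-thiolate in DMF at rt, followed by acidification, releases 32.

**2. Step 15.**
- What may go wrong: the olefination of the α-branched aldehyde may be sluggish, control of the ylidene geometry may be incomplete, and slow amine-induced epimerisation of the aldehyde α-centre may set in during a long reaction.
- Fallback: the phosphorus olefination is replaced by an aldol addition and elimination. It sets out from dioxolanone 3 and aldehyde 25 and comes back at 27.
- 3 is deprotonated with LiHMDS in THF at −78 °C and treated at once with 25 to give the hydroxyalkyl dioxolanone F5 as a diastereomer mixture.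
- MsCl and Et3N in CH2Cl2 at 0 °C convert it into the mesylate F6.
- DBU at 0 °C → rt triggers E1cB elimination, which should settle on the thermodynamically preferred Z-alkylidene compound 27.

**3. Step 12.**
- What may go wrong: methyl may transfer from the mixed organometal in place of alkenyl, the iodoalkene may homocouple, and the diene geometry may partly be lost in the palladium stage.
- Fallback: the C7=C8 double bond is made by olefination instead of forming the C8–C9 single bond by cross-coupling. It sets out from alcohol 13 and alkyne 20 and comes back at 23.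
- Mitsunobu reaction of 13 with 1-phenyl-1H-tetrazole-5-thiol (PPh3, DIAD, THF) gives the tetrazolyl sulfide F7.
- Molybdate-catalysed oxidation with H2O2 in EtOH gives the tetrazolyl sulfone F8.
- In parallel, alane 21 made from 20 is turned into its ate complex with n-BuLi and trapped with paraformaldehyde to give the allylic alcohol F9. MnO2 in CH2Cl2 then oxidises this to the enal F10.
- Julia–Kocienski olefination of F10 with F8 (KHMDS, DME, −60 °C → rt) should form the disubstituted alkene E-selectively and give 23.

**Further compounds**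
F1 | step 16 | 4-methoxy-3-methylfuran-2(5H)-one | COC1=C(C)C(=O)OC1
F2 | step 16 | 5-[(2S,6S,7E,9E)-13-(furan-3-yl)-1-hydroxy-2,6,10-trimethyltrideca-7,9-dien-1-yl]-4-methoxy-3-methylfuran-2(5H)-one (mixture at C5 and C1') | COC1=C(C)C(=O)OC1C(O)[C@@H](C)CCC[C@H](C)/C=C/C=C(\C)CCCc1ccoc1
F3 | step 16 | methanesulfonate of F2 | COC1=C(C)C(=O)OC1C(OS(C)(=O)=O)[C@@H](C)CCC[C@H](C)/C=C/C=C(\C)CCCc1ccoc1
F4 | step 16 | (5Z)-5-[(2S,6S,7E,9E)-13-(furan-3-yl)-2,6,10-trimethyltrideca-7,9-dien-1-ylidene]-4-methoxy-3-methylfuran-2(5H)-one | COC1=C(C)C(=O)O/C1=C\[C@@H](C)CCC[C@H](C)/C=C/C=C(\C)CCCc1ccoc1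
F5 | step 15 | 3-[(2S,6S,7E,9E)-13-(furan-3-yl)-1-hydroxy-2,6,10-trimethyltrideca-7,9-dien-1-yl]-1,4-dioxaspiro[4.5]decan-2-one (mixture at C3 and C1') | O=C1OC2(CCCCC2)OC1C(O)[C@@H](C)CCC[C@H](C)/C=C/C=C(\C)CCCc1ccoc1
F6 | step 15 | methanesulfonate of F5 | O=C1OC2(CCCCC2)OC1C(OS(C)(=O)=O)[C@@H](C)CCC[C@H](C)/C=C/C=C(\C)CCCc1ccoc1
F7 | step 12 | 5-({(2S,6S)-7-[(tert-butyldimethylsilyl)oxy]-2,6-dimethylheptyl}sulfanyl)-1-phenyl-1H-tetrazole | CC(C)(C)[Si](C)(C)OC[C@@H](C)CCC[C@H](C)CSc1nnnn1-c1ccccc1
F8 | step 12 | 5-({(2S,6S)-7-[(tert-butyldimethylsilyl)oxy]-2,6-dimethylheptyl}sulfonyl)-1-phenyl-1H-tetrazole | CC(C)(C)[Si](C)(C)OC[C@@H](C)CCC[C@H](C)CS(=O)(=O)c1nnnn1-c1ccccc1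
F9 | step 12 | (2E)-6-(furan-3-yl)-3-methylhex-2-en-1-ol | OC/C=C(\C)CCCc1ccoc1
F10 | step 12 | (2E)-6-(furan-3-yl)-3-methylhex-2-enal | O=C/C=C(\C)CCCc1ccoc1
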